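## The problem

Target 21 is an achiral flavonol: a chromen-4-one (rings A and C) with ring B on C2, a hydroxyl on C3, hydroxyls on C5 and C7, a methoxy group on C8 and a prenyl ether on C4'. There is no stereocentre, and the prenyl double bond carries two identical methyl groups, so nothing has to be set or relayed stereochemically. The work lies in regiochemistry, oxidation level and functional-group tolerance. Ring A carries four oxygens (O1 on C8a, the 8-methoxy group, 7-OH and 5-OH) that must be told apart: one becomes the pyranone oxygen, one stays methylated and two end free. C3 must bear oxygen, and the usual oxidative entries are poor here: 2',6'-dioxygenated chalcones divert to aurones under alkaline peroxide, and electrophilic oxidants attack the prenyl alkene. Once the prenyl aryl ether is present, hydrogenolysis, strong acids and electrophilic oxidants are excluded, and the 8-methyl ether forbids any global demethylation. The three hydroxyls therefore need protecting groups that leave under fluoride or buffered aprotic conditions, and the air- and base-sensitive polyphenol is unveiled last. The feature that invites the key step is that C3 is a single oxygen-bearing carbon between C4, an acyl carbon on C4a, and C2, a carboxyl-level carbon already bonded to O1 and ring B. Ring C is thus an O-aroylsalicyloyl unit (acyl on C4a, aroyloxy on C8a) closed by one alkoxy-substituted carbon.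

## Retrosynthesis

**21 ⇒ 20 ⇒ 19 (O–C bonds of protecting groups).** The last two operations only release hydroxyls. The 3-oxygen is carried as a 2-(trimethylsilyl)ethyl ether, cleaved by fluoride, and the 5- and 7-oxygens as MOM ethers, cleaved by a silyl triflate buffered with bipyridyl. Benzyl ethers (hydrogenolysis) and methyl ethers (Lewis-acid demethylation) were rejected because the prenyl ether and the 8-methoxy group would not survive their removal. Fluoride is used first, on neutral 19, so that the fragmentation does not have to expel an oxygen from a polyanion; 20 then loses its acetals to give 21.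

**19 ⇒ 15 + 17 (C2=C3 and C3–C4).** Both bonds to C3 are cut, which reduces ring C to the acid chloride 15 and the one-carbon alkoxymethylene ylide 17. Neighbouring cuts were weighed. Cutting only C2–C3 (diketone cyclodehydration) leaves C3 unoxidised. Cutting O1–C2 and Cα–Cβ (chalcone route) meets the aurone problem. The chosen cut brings C3 in already oxygenated with a fluoride-labile group and forms one ring and two skeletal bonds in one flask. The forward reaction must acylate the ylide at the acid chloride and not at the aryl ester, and the resulting acyl ylide 18 must olefinate an ester carbonyl.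

**17 ⇒ 16.** The ylide comes from the phosphonium salt 16 by deprotonation; nothing else is asked.

**15 ⇒ 14 ⇒ 13 ⇒ 12 + 4 (O1–C2 ester bond; carboxyl oxidation level).** The acid chloride is traced to acid 14 (chlorination without HCl, for the sake of the acetals and the prenyl ether), and 14 to aldehyde 13 by oxidation. The aldehyde is kept as a latent carboxyl so that the phenol of 12 can be aroylated with acid 4 without mixed-anhydride complications from a free salicylic acid. Cutting the ester gives two simple aromatics, 12 and 4.

**12 ⇒ 11 (C4a–C4).** The formyl carbon is removed from the only free position ortho to the phenol. Formylation directed by the phenoxide is preferred to electrophilic formylation, which would also address the carbon between the two MOM ethers.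

**11 ⇒ 10 ⇒ 9 ⇒ 7 ⇒ 6 ⇒ 5 (C8–O and oxygen differentiation).** The 8-oxygen is introduced by turning the formyl group of phloroglucinaldehyde 5 into a phenol (Dakin oxidation of 7 to 9) and methylating it (10). Before that the aldehyde does a second job: its hydrogen bond leaves one ortho hydroxyl untouched in the bis-MOM protection (6), and that hydroxyl is marked as a benzyl ether (7). Hydrogenolysis of 10, before any prenyl group is present, frees exactly the phenol that becomes O1 (11). The cost is five routine steps; the gain is that every oxygen of ring A is unambiguous.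

**4 ⇒ 3 ⇒ 1 + 2.** The prenyl ether is made by Williamson alkylation of the paraben 1 with prenyl bromide 2, followed by saponification.

## Roads not taken

**Alternative 1:** carbene-catalysed intramolecular benzoin, cutting C3–C4 of a dihydroflavonol. The dialdehyde A2 (aldehyde 12 O-alkylated by an α-aryl acetaldehyde unit) would be closed by a triazolium-derived carbene and triethylamine to the trans-3-hydroxyflavanone A1.
- Merits: metal-free and catalytic, no stoichiometric phosphorus waste, and C3 arrives oxygenated.
- Weak points: A1 is two hydrogens too rich, so a dehydrogenation to 20 must follow, and it erases both stereocentres the step creates. A2 is an enolisable α-aryl-α-aryloxy aldehyde and awkward to make on the hindered phenol of 12. A carbene adding to that aliphatic aldehyde can expel the α-aryloxy group (internal redox) instead of forming the ring. The aldehyde that must act as acyl-anion donor is the di-ortho-substituted, electron-rich aromatic one.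
- Comparison: no shorter than the chosen plan once A2 and the dehydrogenation are counted. Its better atom economy is outweighed by the fact that the Wittig closure gives the flavonol oxidation level directly.

**Alternative 2:** thermal cyclobutenone ring expansion building ring A, cutting C4a–C5. Heating the squarate-derived 4-methoxy-4-pyranonylcyclobutenone A4 would open it to a dienylketene that closes onto the pyranone carbon destined to be C4a and tautomerises to the 5-hydroxyflavone A3.
- Merits: the oxygen pattern of ring A comes from the cyclobutenone with complete regiocontrol; the 5-hydroxyl arrives free and the 8-methoxy group is set by methylating the carbinol. In this respect it is better than the six-step differentiation of 5.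
- Weak points: A4 needs a 6-metallated 2-aryl-3-alkoxy-4-pyranone and a mono-alkoxycyclobutenedione that must be attacked at one specific carbonyl; both are multistep and base-sensitive. The tert-butyl ether on O7 and the MOM group on O3 of A3 can only be removed with strong acid, the condition the prenyl ether tolerates least.
- Comparison: the chosen plan uses ordinary aromatic chemistry for ring A and keeps the final deprotection under fluoride and buffered conditions.

**Alternative 3:** carbonylative annulation, cutting C4a–C4, C4–C3 and O1–C2. Iodophenol A6, carbon monoxide and arylalkyne A7 would be joined with PdCl2(PPh3)2 and diethylamine to an ynone that closes through the phenol oxygen to flavone A5.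
- Merits: three components in one step. A6 would come from phenol 11 in one step, so this road is about three steps shorter on the longest line than the chosen one. This is a real advantage.
- Weak points: A5 has no oxygen on C3, so a late hydroxylation with a strong base and an oxidant is needed. Iodination of 11 has to choose the position ortho to the hydroxyl over the carbon between the two MOM ethers. Oxidative addition of zerovalent palladium to a di-ortho-substituted, electron-rich aryl iodide is slow. Five-membered closure to an aurone and non-carbonylative coupling to a benzofuran are known competitors.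
- Comparison: the chosen plan sets against the shorter count a C3 oxygen that is in place from the start, a ring size fixed by the substrate, and no metal or carbon monoxide. Its fallback reaches A5 by known chemistry in any case.

Key step: step 12

Assumption: [2-(trimethylsilyl)ethoxymethyl]triphenylphosphonium chloride 16 is taken as a catalogue Wittig salt; if it had to be made, quaternisation of PPh3 with 2-(trimethylsilyl)ethoxymethyl chloride gives it in one operation.

## Route

Step 1
Reactants: 1 methyl 4-hydroxybenzoate; 2 1-bromo-3-methylbut-2-ene (prenyl bromide)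
Product: 3 methyl 4-(3-methylbut-2-enyloxy)benzoate
Conditions: K2CO3, DMF, rt
Reagents that add atoms: none
Why: Williamson ether synthesis; the phenoxide displaces the primary allylic bromide at the unsubstituted terminus, and the ester blocks O-alkylation of the carboxyl.

Step 2
Reactants: 3 methyl 4-(3-methylbut-2-enyloxy)benzoate
Product: 4 4-(3-methylbut-2-enyloxy)benzoic acid
Conditions: LiOH, THF/MeOH/H2O, 50 °C; then 1 M HCl, 0 °C, pH 3–4
Reagents that add atoms: lithium hydroxide, [Li+].[OH-]
Why: Ester saponification; the prenyl ether is inert to base and survives the brief cold acidification.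

Step 3
Reactants: 5 2,4,6-trihydroxybenzaldehyde
Product: 6 2-hydroxy-4,6-bis(methoxymethoxy)benzaldehyde
Conditions: MOMCl (2.2 equiv), i-Pr2NEt, CH2Cl2, 0 °C to rt
Reagents that add atoms: chloromethyl methyl ether, COCCl
Why: O-alkylation with an α-chloro ether; after the first ortho hydroxyl is etherified the remaining one is locked in a hydrogen bond to the aldehyde and stays free, which is the established outcome for this aldehyde.

Step 4
Reactants: 6 2-hydroxy-4,6-bis(methoxymethoxy)benzaldehyde
Product: 7 2-(benzyloxy)-4,6-bis(methoxymethoxy)benzaldehyde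
Conditions: BnBr, K2CO3, DMF, rt to 50 °C
Reagents that add atoms: benzyl bromide, BrCc1ccccc1
Why: Williamson benzylation of the last phenol; it marks the oxygen that will become O1 with a group removable before the prenyl ether enters.

Step 5
Reactants: 7 2-(benzyloxy)-4,6-bis(methoxymethoxy)benzaldehyde
Product: 9 2-(benzyloxy)-4,6-bis(methoxymethoxy)phenol, via aryl formate 8 (not isolated)
Conditions: mCPBA, CH2Cl2, 0 °C to rt; aq. Na2S2O3/NaHCO3 wash; then K2CO3, MeOH, 0 °C
Reagents that add atoms: 3-chloroperoxybenzoic acid, OOC(=O)c1cccc(Cl)c1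
Why: Dakin oxidation in its peracid (Baeyer–Villiger) form; the trialkoxyaryl group migrates far better than hydride, and methanolysis of the formate frees the phenol, which is methylated without storage because it is easily oxidised.

Step 6
Reactants: 9 2-(benzyloxy)-4,6-bis(methoxymethoxy)phenol
Product: 10 1-(benzyloxy)-2-methoxy-3,5-bis(methoxymethoxy)benzene
Conditions: MeI, K2CO3, DMF, rt
Reagents that add atoms: iodomethane, CI
Why: Williamson O-methylation of the only free phenol; this fixes the future 8-methoxy group.

Step 7
Reactants: 10 1-(benzyloxy)-2-methoxy-3,5-bis(methoxymethoxy)benzene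
Product: 11 2-methoxy-3,5-bis(methoxymethoxy)phenol
Conditions: H2 (1 atm), Pd/C, EtOAc, rt
Reagents that add atoms: none
Why: Hydrogenolysis of the benzyl ether; MOM and methyl ethers are inert, and no alkene is present yet.

Step 8
Reactants: 11 2-methoxy-3,5-bis(methoxymethoxy)phenol
Product: 12 2-hydroxy-3-methoxy-4,6-bis(methoxymethoxy)benzaldehyde
Conditions: MgCl2, Et3N, (CH2O)n, MeCN, reflux
Reagents that add atoms: paraformaldehyde (as formaldehyde), C=O
Why: Magnesium-mediated ortho-formylation of a phenol; the magnesium phenoxide delivers formaldehyde only to an ortho carbon, and only one is free, so the carbon between the two MOM ethers is not touched; the basic medium preserves the acetals.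

Step 9
Reactants: 12 2-hydroxy-3-methoxy-4,6-bis(methoxymethoxy)benzaldehyde; 4 4-(3-methylbut-2-enyloxy)benzoic acid
Product: 13 2-formyl-6-methoxy-3,5-bis(methoxymethoxy)phenyl 4-(3-methylbut-2-enyloxy)benzoate
Conditions: EDC·HCl, DMAP, CH2Cl2, 0 °C to rt
Reagents that add atoms: none
Why: Steglich esterification; the acylpyridinium is reactive enough for the hindered, hydrogen-bonded phenol, and the conditions are neutral for MOM and prenyl groups; this places O1 and C2 with ring B.

Step 10
Reactants: 13 2-formyl-6-methoxy-3,5-bis(methoxymethoxy)phenyl 4-(3-methylbut-2-enyloxy)benzoate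
Product: 14 3-methoxy-4,6-bis(methoxymethoxy)-2-{[4-(3-methylbut-2-enyloxy)benzoyl]oxy}benzoic acid
Conditions: NaClO2, NaH2PO4, 2-methyl-2-butene (large excess), t-BuOH/THF/H2O, 0 °C to rt
Reagents that add atoms: sodium chlorite, [Na+].[O-]Cl=O
Why: Pinnick oxidation; chlorous acid oxidises the hindered aldehyde at pH 3–4, where aryl ester and acetals persist, and the excess scavenger alkene removes hypochlorous acid before it reaches the prenyl alkene or the electron-rich ring.

Step 11
Reactants: 14 3-methoxy-4,6-bis(methoxymethoxy)-2-{[4-(3-methylbut-2-enyloxy)benzoyl]oxy}benzoic acid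
Product: 15 3-methoxy-4,6-bis(methoxymethoxy)-2-{[4-(3-methylbut-2-enyloxy)benzoyl]oxy}benzoyl chloride
Conditions: 1-chloro-N,N,2-trimethylprop-1-en-1-amine (1.05 equiv), CH2Cl2, 0 °C to rt; evaporate, use crude at once
Reagents that add atoms: 1-chloro-N,N,2-trimethylprop-1-en-1-amine, CC(C)=C(Cl)N(C)C
Why: Acid chloride formation with an α-chloroenamine; the acid proton ends on carbon of the amide by-product, so no HCl is liberated and the acetals and prenyl ether are not exposed to acid.

Step 12
Reactants: 15 3-methoxy-4,6-bis(methoxymethoxy)-2-{[4-(3-methylbut-2-enyloxy)benzoyl]oxy}benzoyl chloride; 16 [2-(trimethylsilyl)ethoxymethyl]triphenylphosphonium chloride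
Product: 19 8-methoxy-5,7-bis(methoxymethoxy)-2-[4-(3-methylbut-2-enyloxy)phenyl]-3-[2-(trimethylsilyl)ethoxy]chromen-4-one, via alkoxymethylene ylide 17 (not isolated), via acyl ylide 18 (not isolated)
Conditions: 16 (2.2 equiv), NaN(SiMe3)2 (2.1 equiv), THF, −78 to 0 °C; 15 added slowly at −78 °C, then to rt; solvent changed to toluene, 110 °C
Reagents that add atoms: none
Why: Proposed new method: ylide 17 is C-acylated by the acid chloride of 15, by far the more electrophilic of the two acyl groups, and a second equivalent of 17 removes the acidic proton of the resulting phosphonium ion to give the acyl-stabilised α-alkoxy ylide 18, forming C3–C4. On heating, the ylide carbon of 18 adds to the neighbouring aryl ester carbonyl and the oxaphosphetane collapses with loss of Ph3P=O, an intramolecular Wittig olefination that forms C2=C3. The closest known reaction type is the chromone and flavone synthesis by intramolecular ester olefination of acylphosphoranes made from O-acylsalicylic acid derivatives and unsubstituted or silylated methylene ylides; an α-alkoxy ylide has not been used in it, and the α-oxygen should raise the nucleophilicity of the ylide carbon at the price of a more crowded, fully substituted alkene. Ring C closes in a 6-exo-trig addition of C3 to the ester carbonyl carbon, and the ortho relationship of the two acyl groups on C4a and C8a fixes the ring size. No stereocentre is formed. The step needs acylation at the acid chloride and not at the ester, which the reactivity gap and the low temperature secure, and C- over O-acylation, which is the normal course for non-stabilised ylides. MOM, prenyl and silylethyl ethers are inert to the ylide and to the base-free thermal stage, which stays well below the temperature of an aryl prenyl ether Claisen rearrangement.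

Step 13
Reactants: 19 8-methoxy-5,7-bis(methoxymethoxy)-2-[4-(3-methylbut-2-enyloxy)phenyl]-3-[2-(trimethylsilyl)ethoxy]chromen-4-one
Product: 20 3-hydroxy-8-methoxy-5,7-bis(methoxymethoxy)-2-[4-(3-methylbut-2-enyloxy)phenyl]chromen-4-one
Conditions: Bu4NF, THF, rt to 50 °C, under argon; aq. NH4Cl
Reagents that add atoms: none
Why: Fluoride-induced fragmentation of a 2-(trimethylsilyl)ethyl ether, as known for aryl ethers of this type; attack at silicon expels ethene and the 3-oxidochromenone, a leaving group of phenoxide quality, while MOM and prenyl ethers are inert to fluoride.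

Step 14
Reactants: 20 3-hydroxy-8-methoxy-5,7-bis(methoxymethoxy)-2-[4-(3-methylbut-2-enyloxy)phenyl]chromen-4-one
Product: 21 3,5,7-trihydroxy-8-methoxy-2-[4-(3-methylbut-2-enyloxy)phenyl]chromen-4-one (3,5,7-trihydroxy-8-methoxy-4'-prenyloxyflavone)
Conditions: Me3SiOTf, 2,2'-bipyridyl, CH2Cl2, 0 °C to rt; then H2O, aq. NaHCO3
Reagents that add atoms: none
Why: Chemoselective cleavage of aromatic MOM ethers by a silyl triflate–bipyridyl complex; the acetals are converted to aryl silyl ethers under buffered aprotic conditions and water hydrolyses these together with the transient 3-O-silyl ether, so no free protic acid meets the prenyl ether and the methyl ether is untouched.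

## Compound list

1 | methyl 4-hydroxybenzoate | COC(=O)c1ccc(O)cc1 | starting material
2 | 1-bromo-3-methylbut-2-ene | CC(C)=CCBr | starting material
3 | methyl 4-(3-methylbut-2-enyloxy)benzoate | COC(=O)c1ccc(OCC=C(C)C)cc1 | intermediate
4 | 4-(3-methylbut-2-enyloxy)benzoic acid | OC(=O)c1ccc(OCC=C(C)C)cc1 | intermediate
5 | 2,4,6-trihydroxybenzaldehyde | O=Cc1c(O)cc(O)cc1O | starting material
6 | 2-hydroxy-4,6-bis(methoxymethoxy)benzaldehyde | O=Cc1c(O)cc(OCOC)cc1OCOC | intermediate
7 | 2-(benzyloxy)-4,6-bis(methoxymethoxy)benzaldehyde | O=Cc1c(OCc2ccccc2)cc(OCOC)cc1OCOC | intermediate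
8 | 2-(benzyloxy)-4,6-bis(methoxymethoxy)phenyl formate | O=COc1c(OCc2ccccc2)cc(OCOC)cc1OCOC | intermediate
9 | 2-(benzyloxy)-4,6-bis(methoxymethoxy)phenol | Oc1c(OCc2ccccc2)cc(OCOC)cc1OCOC | intermediate
10 | 1-(benzyloxy)-2-methoxy-3,5-bis(methoxymethoxy)benzene | COc1c(OCc2ccccc2)cc(OCOC)cc1OCOC | intermediate
11 | 2-methoxy-3,5-bis(methoxymethoxy)phenol | COc1c(O)cc(OCOC)cc1OCOC | intermediate
12 | 2-hydroxy-3-methoxy-4,6-bis(methoxymethoxy)benzaldehyde | COc1c(O)c(C=O)c(OCOC)cc1OCOC | intermediate
13 | 2-formyl-6-methoxy-3,5-bis(methoxymethoxy)phenyl 4-(3-methylbut-2-enyloxy)benzoate | COc1c(OC(=O)c2ccc(OCC=C(C)C)cc2)c(C=O)c(OCOC)cc1OCOC | intermediate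
14 | 3-methoxy-4,6-bis(methoxymethoxy)-2-{[4-(3-methylbut-2-enyloxy)benzoyl]oxy}benzoic acid | COc1c(OC(=O)c2ccc(OCC=C(C)C)cc2)c(C(=O)O)c(OCOC)cc1OCOC | intermediate
15 | 3-methoxy-4,6-bis(methoxymethoxy)-2-{[4-(3-methylbut-2-enyloxy)benzoyl]oxy}benzoyl chloride | COc1c(OC(=O)c2ccc(OCC=C(C)C)cc2)c(C(Cl)=O)c(OCOC)cc1OCOC | intermediate
16 | [2-(trimethylsilyl)ethoxymethyl]triphenylphosphonium chloride | C[Si](C)(C)CCOC[P+](c1ccccc1)(c1ccccc1)c1ccccc1.[Cl-] | starting material
17 | {[2-(trimethylsilyl)ethoxy]methylene}triphenylphosphorane | C[Si](C)(C)CCOC=P(c1ccccc1)(c1ccccc1)c1ccccc1 | intermediate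
18 | 6-methoxy-3,5-bis(methoxymethoxy)-2-{[2-(trimethylsilyl)ethoxy](triphenyl-λ5-phosphanylidene)acetyl}phenyl 4-(3-methylbut-2-enyloxy)benzoate | COc1c(OC(=O)c2ccc(OCC=C(C)C)cc2)c(C(=O)C(OCC[Si](C)(C)C)=P(c2ccccc2)(c2ccccc2)c2ccccc2)c(OCOC)cc1OCOC | intermediate
19 | 8-methoxy-5,7-bis(methoxymethoxy)-2-[4-(3-methylbut-2-enyloxy)phenyl]-3-[2-(trimethylsilyl)ethoxy]chromen-4-one | COc1c(OCOC)cc(OCOC)c2c(=O)c(OCC[Si](C)(C)C)c(-c3ccc(OCC=C(C)C)cc3)oc12 | intermediate
20 | 3-hydroxy-8-methoxy-5,7-bis(methoxymethoxy)-2-[4-(3-methylbut-2-enyloxy)phenyl]chromen-4-one | COc1c(OCOC)cc(OCOC)c2c(=O)c(O)c(-c3ccc(OCC=C(C)C)cc3)oc12 | intermediate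
21 | 3,5,7-trihydroxy-8-methoxy-2-[4-(3-methylbut-2-enyloxy)phenyl]chromen-4-one | COc1c(O)cc(O)c2c(=O)c(O)c(-c3ccc(OCC=C(C)C)cc3)oc12 | target

## Step count and least certain steps

Total: 14 steps. Longest linear sequence: 12 steps (steps 3–14 from 5); steps 1–2 form the side branch that joins at step 9.

**Step 12 (key step).** Two processes are most likely to go wrong. The first is aroyl transfer: attack of the non-stabilised ylide, or of the enolate oxygen of the acyl ylide, on the aryl ester strips ring B from O1. The second is failure of the hindered α-alkoxy acyl ylide to add to the ester carbonyl at a temperature the prenyl ether tolerates, since the alkene to be formed is fully substituted. Fallback by known chemistry, from 15 back to 20: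
- 15 is treated with methylenetriphenylphosphorane (two equivalents) to give 6-methoxy-3,5-bis(methoxymethoxy)-2-[(triphenyl-λ5-phosphanylidene)acetyl]phenyl 4-(3-methylbut-2-enyloxy)benzoate F1.
- Heating in toluene closes F1, by the established intramolecular ester olefination, to 8-methoxy-5,7-bis(methoxymethoxy)-2-[4-(3-methylbut-2-enyloxy)phenyl]chromen-4-one F2 (the same flavone as A5).
- C3 of F2 is lithiated with lithium diisopropylamide at −78 °C, trapped with B(OMe)3 and oxidised with H2O2/AcOH, giving 20. This also makes step 13 unnecessary.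

**Step 11.** The activated carboxyl sits next to a MOM ether and an aryl ester. Cyclisation of the acetal oxygen onto the acyl chloride (loss of the MOM group) or aroyl migration may consume 15 before it meets the ylide. Fallback, from 14 back to 19: 14 is activated with 1,1'-carbonyldiimidazole to 2-(1H-imidazole-1-carbonyl)-6-methoxy-3,5-bis(methoxymethoxy)phenyl 4-(3-methylbut-2-enyloxy)benzoate F3. This chloride-free acyl donor is known to C-acylate phosphorus ylides, and with 17 it gives 18 and, on heating, 19.

**Step 14.** Silylation of the prenyl ether oxygen may compete with that of the acetals and lead to ionisation and loss of the prenyl group, because the allylic cation is well stabilised. Fallback, from 12 back to 21, in which the acetals are cleaved before the prenyl group exists: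
- 12 is esterified (EDC·HCl, DMAP) with commercial 4-(prop-2-enyloxy)benzoic acid to 2-formyl-6-methoxy-3,5-bis(methoxymethoxy)phenyl 4-(prop-2-enyloxy)benzoate F4.
- Pinnick oxidation gives 3-methoxy-4,6-bis(methoxymethoxy)-2-{[4-(prop-2-enyloxy)benzoyl]oxy}benzoic acid F5.
- The chloroenamine gives 3-methoxy-4,6-bis(methoxymethoxy)-2-{[4-(prop-2-enyloxy)benzoyl]oxy}benzoyl chloride F6.
- Ylide 17 gives 6-methoxy-3,5-bis(methoxymethoxy)-2-{[2-(trimethylsilyl)ethoxy](triphenyl-λ5-phosphanylidene)acetyl}phenyl 4-(prop-2-enyloxy)benzoate F7.
- Heating gives 8-methoxy-5,7-bis(methoxymethoxy)-2-[4-(prop-2-enyloxy)phenyl]-3-[2-(trimethylsilyl)ethoxy]chromen-4-one F8.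
- Fluoride gives 3-hydroxy-8-methoxy-5,7-bis(methoxymethoxy)-2-[4-(prop-2-enyloxy)phenyl]chromen-4-one F9.
- Methanolic HCl, harmless to an allyl ether, gives 3,5,7-trihydroxy-8-methoxy-2-[4-(prop-2-enyloxy)phenyl]chromen-4-one F10.
- Olefin cross-metathesis with 2-methyl-2-butene (second-generation Grubbs catalyst) converts the allyl ether into the prenyl ether, giving 21.

## Further compounds

F1 | step 12 | 6-methoxy-3,5-bis(methoxymethoxy)-2-[(triphenyl-λ5-phosphanylidene)acetyl]phenyl 4-(3-methylbut-2-enyloxy)benzoate | COc1c(OC(=O)c2ccc(OCC=C(C)C)cc2)c(C(=O)C=P(c2ccccc2)(c2ccccc2)c2ccccc2)c(OCOC)cc1OCOC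
F2 | step 12 | 8-methoxy-5,7-bis(methoxymethoxy)-2-[4-(3-methylbut-2-enyloxy)phenyl]chromen-4-one | COc1c(OCOC)cc(OCOC)c2c(=O)cc(-c3ccc(OCC=C(C)C)cc3)oc12
F3 | step 11 | 2-(1H-imidazole-1-carbonyl)-6-methoxy-3,5-bis(methoxymethoxy)phenyl 4-(3-methylbut-2-enyloxy)benzoate | COc1c(OC(=O)c2ccc(OCC=C(C)C)cc2)c(C(=O)n2ccnc2)c(OCOC)cc1OCOC
F4 | step 14 | 2-formyl-6-methoxy-3,5-bis(methoxymethoxy)phenyl 4-(prop-2-enyloxy)benzoate | COc1c(OC(=O)c2ccc(OCC=C)cc2)c(C=O)c(OCOC)cc1OCOC
F5 | step 14 | 3-methoxy-4,6-bis(methoxymethoxy)-2-{[4-(prop-2-enyloxy)benzoyl]oxy}benzoic acid | COc1c(OC(=O)c2ccc(OCC=C)cc2)c(C(=O)O)c(OCOC)cc1OCOC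
F6 | step 14 | 3-methoxy-4,6-bis(methoxymethoxy)-2-{[4-(prop-2-enyloxy)benzoyl]oxy}benzoyl chloride | COc1c(OC(=O)c2ccc(OCC=C)cc2)c(C(Cl)=O)c(OCOC)cc1OCOC
F7 | step 14 | 6-methoxy-3,5-bis(methoxymethoxy)-2-{[2-(trimethylsilyl)ethoxy](triphenyl-λ5-phosphanylidene)acetyl}phenyl 4-(prop-2-enyloxy)benzoate | COc1c(OC(=O)c2ccc(OCC=C)cc2)c(C(=O)C(OCC[Si](C)(C)C)=P(c2ccccc2)(c2ccccc2)c2ccccc2)c(OCOC)cc1OCOC
F8 | step 14 | 8-methoxy-5,7-bis(methoxymethoxy)-2-[4-(prop-2-enyloxy)phenyl]-3-[2-(trimethylsilyl)ethoxy]chromen-4-one | COc1c(OCOC)cc(OCOC)c2c(=O)c(OCC[Si](C)(C)C)c(-c3ccc(OCC=C)cc3)oc12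
F9 | step 14 | 3-hydroxy-8-methoxy-5,7-bis(methoxymethoxy)-2-[4-(prop-2-enyloxy)phenyl]chromen-4-one | COc1c(OCOC)cc(OCOC)c2c(=O)c(O)c(-c3ccc(OCC=C)cc3)oc12
F10 | step 14 | 3,5,7-trihydroxy-8-methoxy-2-[4-(prop-2-enyloxy)phenyl]chromen-4-one | COc1c(O)cc(O)c2c(=O)c(O)c(-c3ccc(OCC=C)cc3)oc12
A1 | alternative 1 | trans-3-hydroxy-8-methoxy-5,7-bis(methoxymethoxy)-2-[4-(3-methylbut-2-enyloxy)phenyl]chroman-4-one (racemic, one enantiomer drawn) | CC(C)=CCOc1ccc(cc1)[C@@H]1[C@H](C(=O)c2c(OCOC)cc(OCOC)c(OC)c2O1)O
A2 | alternative 1 | 3-methoxy-4,6-bis(methoxymethoxy)-2-{1-[4-(3-methylbut-2-enyloxy)phenyl]-2-oxoethoxy}benzaldehyde (racemic) | COc1c(OC(C=O)c2ccc(OCC=C(C)C)cc2)c(C=O)c(OCOC)cc1OCOC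
A3 | alternative 2 | 7-tert-butoxy-5-hydroxy-8-methoxy-3-(methoxymethoxy)-2-[4-(3-methylbut-2-enyloxy)phenyl]chromen-4-one | COc1c(OC(C)(C)C)cc(O)c2c(=O)c(OCOC)c(-c3ccc(OCC=C(C)C)cc3)oc12
A4 | alternative 2 | 3-tert-butoxy-4-methoxy-4-{5-(methoxymethoxy)-6-[4-(3-methylbut-2-enyloxy)phenyl]-4-oxo-4H-pyran-2-yl}cyclobut-2-en-1-one (racemic) | COC1(C(OC(C)(C)C)=CC1=O)c1cc(=O)c(OCOC)c(-c2ccc(OCC=C(C)C)cc2)o1
A5 | alternative 3 | 8-methoxy-5,7-bis(methoxymethoxy)-2-[4-(3-methylbut-2-enyloxy)phenyl]chromen-4-one | COc1c(OCOC)cc(OCOC)c2c(=O)cc(-c3ccc(OCC=C(C)C)cc3)oc12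
A6 | alternative 3 | 2-iodo-6-methoxy-3,5-bis(methoxymethoxy)phenol | COc1c(O)c(I)c(OCOC)cc1OCOC
A7 | alternative 3 | 1-ethynyl-4-(3-methylbut-2-enyloxy)benzene | C#Cc1ccc(OCC=C(C)C)cc1
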